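**Retrosynthetic overview**

1. The three ester C–O bonds are cut last and one at a time. Each is made by a Mitsunobu inversion with one equivalent of amino alcohol 8, in the order quaternary (C1) ester, C3 ester, side-chain ester. The order follows from how the carboxyl groups are unmasked: hindered methyl ester (LiOH), aminoquinoline amide (Boc2O, then LiOH/H2O2), tert-butyl ester (CF3CO2H).
2. Alcohol 8 comes from ketone 7, and 7 from the flat N-methylpyridinium salt 5 by one enantioselective all-cis dearomative hydrogenation (key step). Ring order: pyridine (bought), cyclopentanone (Pd α-arylation), piperidine (dearomatisation).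
3. The cyclobutane is not made from its two olefin halves. It is formed first from methyl coumalate (4π-photocyclisation, hydrogenation), and its substituents are then set one at a time: amide-directed C–H vinylation (breaks the mirror symmetry), epimerisation/enolate methylation, side-chain coupling, amide-directed C–H arylation.

Assumption: the SMILES is taken as drawn, so the alcohol units are (4R,4aS,6R,7S,7aR) (this ester residue is written Alk below) and on the cyclobutane the aryl group, the neighbouring ester and the ring methyl share one face while the side chain and the quaternary ester share the other; 1, 2, 9, 11, 13, 14 and 18 are taken to be catalogue compounds.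

**Route**

Step 1
Reactants: 1 3-bromo-4,5-dimethylpyridine; 2 N-methoxy-N-methylpropanamide
Product: 3 1-(3-bromo-5-methylpyridin-4-yl)butan-2-one
Conditions: LiN(iPr)2 (1.1 equiv), THF, −78 °C; then 2 (1.2 equiv), −78 → 0 °C; H2O
Reagents that add atoms: none
Why: Lateral (picolyl) lithiation of the 4-methyl group, the only one conjugated to the ring nitrogen, followed by Weinreb-amide acylation, which stops at the ketone; no stereocenter.

Step 2
Reactants: 3 1-(3-bromo-5-methylpyridin-4-yl)butan-2-one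
Product: 4 4,7-dimethyl-5,7-dihydro-6H-cyclopenta[c]pyridin-6-one
Conditions: Pd2(dba)3 (2.5 mol%), Xantphos (6 mol%), NaOtBu (2.2 equiv), toluene, 80 °C
Reagents that add atoms: none
Why: Intramolecular palladium-catalysed ketone α-arylation (Buchwald–Hartwig type): only the ethyl-side enolate can reach the C–Br bond through a six-membered palladacycle, so the five-membered ring closes, and the product rests as its enolate, which protects it from a second arylation; C7 is labile and racemic at this stage.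

Step 3
Reactants: 4 4,7-dimethyl-5,7-dihydro-6H-cyclopenta[c]pyridin-6-one
Product: 5 2,4,7-trimethyl-6-oxo-6,7-dihydro-5H-cyclopenta[c]pyridin-2-ium iodide
Conditions: MeI (1.5 equiv), acetone, 40 °C
Reagents that add atoms: iodomethane, CI
Why: Menshutkin N-alkylation at the only basic nitrogen installs the N-methyl group and activates the ring for reduction; no stereocenter.

Step 4 (key step)
Reactants: 5 2,4,7-trimethyl-6-oxo-6,7-dihydro-5H-cyclopenta[c]pyridin-2-ium iodide
Product: 7 (4R,4aS,7S,7aR)-2,4,7-trimethyloctahydro-6H-cyclopenta[c]pyridin-6-one, via cis-fused ammonium iodide 6 (not isolated)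
Conditions: [Ir(cod)Cl]2 (1 mol%), SegPhos (2.2 mol%; the antipode that gives 7, chosen by screening), H2 (50 bar), THF/CH2Cl2 1:1, 30 °C; then K2CO3 (2 equiv), MeOH, 25 °C
Reagents that add atoms: none
Why: Proposed new method: a monovalent-iridium hydride carrying a chiral bisphosphine transfers the first hydride to the ring carbon para to nitrogen (C4a), whose two faces differ by the flanking 4-methyl group and the fused ketone arm, so this transfer fixes the absolute configuration; hydrogen iodide then protonates both enamine carbons (C4, C7a) on the convex face that already carries H-4a, and the iminium carbons reduced next (C1, C3) are not stereogenic, so the three ring hydrogens end cis; carbonate finally equilibrates C7 through the enolate to the epimer with methyl trans to C1 (7S); the closest known reaction type is the [Ir(cod)Cl]2/bisphosphine hydrogenation of N-alkylpyridinium halides and the [Rh(cod)2]OTf/JosiPhos hydrogenation of 3-substituted pyridinium salts, neither yet applied to a 3,4,5-trisubstituted salt.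

Step 5
Reactants: 7 (4R,4aS,7S,7aR)-2,4,7-trimethyloctahydro-6H-cyclopenta[c]pyridin-6-one
Product: 8 (4R,4aS,6S,7S,7aR)-2,4,7-trimethyloctahydro-1H-cyclopenta[c]pyridin-6-ol
Conditions: NaBH4 (1.5 equiv), MeOH, −40 °C
Reagents that add atoms: none
Why: Substrate-controlled borohydride reduction: hydride enters from the convex face of the cis-fused bicycle, giving the concave (6S) alcohol trans to the 7-methyl group, the epimer needed for the Mitsunobu inversions in steps 15, 17 and 18.

Step 6
Reactants: 9 4-iodo-2-methoxyphenol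
Product: 10 4-iodo-2-methoxyphenyl acetate
Conditions: Ac2O (1.2 equiv), pyridine, DMAP (2 mol%), CH2Cl2, 0 → 25 °C
Reagents that add atoms: acetic anhydride, CC(=O)OC(C)=O
Why: O-Acetylation masks the phenol for the silver-mediated C–H arylation; the acetate is lost again in step 14; no stereocenter.

Step 7
Reactants: 11 tert-butyl acetoacetate
Product: 12 tert-butyl (E)-3-{[(trifluoromethyl)sulfonyl]oxy}but-2-enoate
Conditions: Tf2O (1.3 equiv), 25% aq. Me4NOH (3 equiv), hexane, 5 °C
Reagents that add atoms: trifluoromethanesulfonic anhydride, O=S(=O)(OS(=O)(=O)C(F)(F)F)C(F)(F)F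
Why: Enol triflate formation from the non-chelated ammonium enolate of a β-keto ester gives the E isomer (triflate trans to the ester), which later fixes the side-chain olefin geometry; the tert-butyl ester is the acid-labile member of the three differentiated carboxyl groups.

Step 8
Reactants: 13 methyl coumalate; 14 8-aminoquinoline
Product: 17 methyl cis-3-(quinolin-8-ylcarbamoyl)cyclobutane-1-carboxylate, via photopyrone 15 (not isolated), via cis acid 16 (not isolated)
Conditions: hν (450 W Hg lamp, Pyrex), CH2Cl2, 15 °C; then H2 (1 atm), Pt/C; then 14 (1.1 equiv), EDC·HCl, DMAP, 0 → 25 °C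
Reagents that add atoms: none
Why: Photochemical 4π-electrocyclisation of the 2-pyranone, hydrogenation/hydrogenolysis of the strained allylic lactone from the exo face (hence cis-1,3) and carbodiimide amidation install the bidentate directing group; the product has a mirror plane and is achiral.

Step 9
Reactants: 17 methyl cis-3-(quinolin-8-ylcarbamoyl)cyclobutane-1-carboxylate; 18 iodoethene
Product: 19 racemic methyl (1R*,2S*,3S*)-2-ethenyl-3-(quinolin-8-ylcarbamoyl)cyclobutane-1-carboxylate (all-cis)
Conditions: Pd(OAc)2 (10 mol%), AgOAc (1.5 equiv), 18 (1.5 equiv), toluene/HFIP 4:1, 80 °C, sealed tube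
Reagents that add atoms: none
Why: 8-Aminoquinoline-directed β-C(sp3)–H alkenylation through a five-membered palladacycle (divalent/tetravalent palladium cycle): only a C–H cis to the amide can be palladated, so vinyl ends cis to amide and ester; either enantiotopic CH2 reacts, so the mirror symmetry is broken to a racemate.

Step 10
Reactants: 19 racemic methyl (1R*,2S*,3S*)-2-ethenyl-3-(quinolin-8-ylcarbamoyl)cyclobutane-1-carboxylate
Product: 20 methyl (1R,2S,3S)-2-ethenyl-3-(quinolin-8-ylcarbamoyl)cyclobutane-1-carboxylate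
Conditions: preparative SFC, amylose tris(3,5-dimethylphenylcarbamate) stationary phase, CO2/MeOH
Reagents that add atoms: none
Why: Chromatographic resolution of the racemate at the first chiral intermediate; every later ring stereocenter is set relative to the vinyl-bearing carbon, so this separation fixes the absolute configuration of the cyclobutane.

Step 11
Reactants: 20 methyl (1R,2S,3S)-2-ethenyl-3-(quinolin-8-ylcarbamoyl)cyclobutane-1-carboxylate
Product: 22 methyl (1R,2S,3R)-2-ethenyl-1-methyl-3-(quinolin-8-ylcarbamoyl)cyclobutane-1-carboxylate (ester cis to vinyl; amide trans to vinyl), via amide epimer 21 (not isolated)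
Conditions: LiOtBu (2 equiv), THF, 50 °C; then −78 °C, KN(SiMe3)2 (1.5 equiv), MeI (1.3 equiv), → −40 °C; H2O
Reagents that add atoms: iodomethane, CI
Why: Base-mediated thermodynamic epimerisation α to the amide relieves the cis-1,2 amide/vinyl strain, then enolate alkylation of the ester, which reacts at carbon as the more basic site of the dianion, brings methyl in anti to the adjacent vinyl group, so the quaternary center has methyl trans and ester cis to vinyl.

Step 12
Reactants: 22 methyl (1R,2S,3R)-2-ethenyl-1-methyl-3-(quinolin-8-ylcarbamoyl)cyclobutane-1-carboxylate; 12 tert-butyl (E)-3-{[(trifluoromethyl)sulfonyl]oxy}but-2-enoate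
Product: 24 methyl (1R,2S,3R)-2-[(3E)-5-tert-butoxy-3-methyl-5-oxopent-3-en-1-yl]-1-methyl-3-(quinolin-8-ylcarbamoyl)cyclobutane-1-carboxylate, via alkylborane 23 (not isolated)
Conditions: 9-BBN dimer (0.75 equiv), THF, 0 → 25 °C; then 12 (1.3 equiv), Pd(dppf)Cl2 (5 mol%), K3PO4 (3 equiv), DMF/H2O 20:1, 50 °C
Reagents that add atoms: none
Why: Anti-Markovnikov hydroboration followed by B-alkyl Suzuki–Miyaura coupling, which retains the triflate geometry and so gives the E-trisubstituted enoate; no ring stereocenter is touched.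

Step 13
Reactants: 24 methyl (1R,2S,3R)-2-[(3E)-5-tert-butoxy-3-methyl-5-oxopent-3-en-1-yl]-1-methyl-3-(quinolin-8-ylcarbamoyl)cyclobutane-1-carboxylate; 10 4-iodo-2-methoxyphenyl acetate
Product: 25 methyl (1S,2S,3S,4R)-4-(4-acetoxy-3-methoxyphenyl)-2-[(3E)-5-tert-butoxy-3-methyl-5-oxopent-3-en-1-yl]-1-methyl-3-(quinolin-8-ylcarbamoyl)cyclobutane-1-carboxylate (aryl cis to amide carbon and ring methyl)
Conditions: Pd(OAc)2 (10 mol%), 10 (3 equiv), AgOAc (2 equiv), tBuCO2H (30 mol%), t-AmOH, 100 °C
Reagents that add atoms: none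
Why: Second 8-aminoquinoline-directed C(sp3)–H arylation: the only methylene C–H still cis to the epimerised amide lies on the face of the ring methyl, so the aryl group is forced cis to the amide carbon and to the methyl group, while the cis methine C–H at the chain-bearing carbon is too hindered to be palladated, and the weakly acidic carboxylate medium spares the tert-butyl ester.

Step 14
Reactants: 25 methyl (1S,2S,3S,4R)-4-(4-acetoxy-3-methoxyphenyl)-2-[(3E)-5-tert-butoxy-3-methyl-5-oxopent-3-en-1-yl]-1-methyl-3-(quinolin-8-ylcarbamoyl)cyclobutane-1-carboxylate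
Product: 26 (1S,2S,3S,4R)-2-[(3E)-5-tert-butoxy-3-methyl-5-oxopent-3-en-1-yl]-4-(4-hydroxy-3-methoxyphenyl)-1-methyl-3-(quinolin-8-ylcarbamoyl)cyclobutane-1-carboxylic acid
Conditions: LiOH·H2O (10 equiv), THF/MeOH/H2O 3:1:1, 60 °C; then 1 M HCl to pH 3, 0 °C
Reagents that add atoms: lithium hydroxide, [Li+].[OH-]
Why: Saponification by acyl–oxygen cleavage removes the aryl acetate and, on heating, the hindered quaternary methyl ester, while the tert-butyl enoate and the secondary aminoquinoline amide resist hydroxide at this temperature; C1 is quaternary and C3 is α to an amide that does not enolise in aqueous base, so no stereocenter moves.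

Step 15
Reactants: 26 (1S,2S,3S,4R)-2-[(3E)-5-tert-butoxy-3-methyl-5-oxopent-3-en-1-yl]-4-(4-hydroxy-3-methoxyphenyl)-1-methyl-3-(quinolin-8-ylcarbamoyl)cyclobutane-1-carboxylic acid; 8 (4R,4aS,6S,7S,7aR)-2,4,7-trimethyloctahydro-1H-cyclopenta[c]pyridin-6-ol
Product: 27 Alk (1S,2S,3S,4R)-2-[(3E)-5-tert-butoxy-3-methyl-5-oxopent-3-en-1-yl]-4-(4-hydroxy-3-methoxyphenyl)-1-methyl-3-(quinolin-8-ylcarbamoyl)cyclobutane-1-carboxylate
Conditions: 8 (1.2 equiv), PPh3 (2.0 equiv), DIAD (2.0 equiv), THF, 0 → 25 °C
Reagents that add atoms: none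
Why: Mitsunobu esterification: the carboxylic acid (pKa about 5) is the only group acidic enough to be engaged before the phenol (pKa about 10) and the anilide N–H, and its carboxylate displaces the alkoxyphosphonium ion of 8 with inversion, turning (6S) into the (6R) ester; an SN2 attack by oxygen is little slowed by the quaternary carbon next to the carboxylate, and the tertiary amine is inert.

Step 16
Reactants: 27 Alk (1S,2S,3S,4R)-2-[(3E)-5-tert-butoxy-3-methyl-5-oxopent-3-en-1-yl]-4-(4-hydroxy-3-methoxyphenyl)-1-methyl-3-(quinolin-8-ylcarbamoyl)cyclobutane-1-carboxylate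
Product: 29 (1S,2R,3S,4S)-3-(AlkO-carbonyl)-4-[(3E)-5-tert-butoxy-3-methyl-5-oxopent-3-en-1-yl]-2-(4-hydroxy-3-methoxyphenyl)-3-methylcyclobutane-1-carboxylic acid, via bis-Boc imide 28 (not isolated)
Conditions: Boc2O (5 equiv), DMAP (0.5 equiv), MeCN, 50 °C; evaporate; then LiOH·H2O (6 equiv), 30% H2O2 (8 equiv), THF/H2O 3:1, 0 °C, 2 h; aq. Na2SO3, 0 °C; 1 M HCl to pH 7
Reagents that add atoms: hydrogen peroxide, OO
Why: N-Boc activation twists the amide so that hydroperoxide cleaves the acyl–N bond (activated-amide hydrolysis) and the transient aryl carbonate falls off with it, while the hindered Alk ester and the tert-butyl ester are not attacked at 0 °C and the tertiary amine is oxidised only slowly by cold basic peroxide; the C3 stereocenter is safe once it is a carboxylate.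

Step 17
Reactants: 29 (1S,2R,3S,4S)-3-(AlkO-carbonyl)-4-[(3E)-5-tert-butoxy-3-methyl-5-oxopent-3-en-1-yl]-2-(4-hydroxy-3-methoxyphenyl)-3-methylcyclobutane-1-carboxylic acid; 8 (4R,4aS,6S,7S,7aR)-2,4,7-trimethyloctahydro-1H-cyclopenta[c]pyridin-6-ol
Product: 31 1,3-bis(Alk) ester of (1S,2R,3S,4S)-4-[(3E)-4-carboxy-3-methylbut-3-en-1-yl]-2-(4-hydroxy-3-methoxyphenyl)-1-methylcyclobutane-1,3-dicarboxylic acid, via tert-butyl ester 30 (not isolated)
Conditions: 8 (1.2 equiv), PPh3 (2.0 equiv), DIAD (2.0 equiv), THF, 0 → 25 °C; evaporate; then CF3CO2H/CH2Cl2 1:3, 0 → 25 °C; evaporate; aq. NaHCO3 to pH 7, CHCl3/iPrOH extraction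
Reagents that add atoms: none
Why: Second Mitsunobu inversion, now at the C3 carboxylate of the zwitterionic amino acid, followed in the same flask by acidolysis of the tert-butyl ester (alkyl–oxygen cleavage with loss of 2-methylpropene), which leaves both Alk esters and the E olefin untouched.

Step 18
Reactants: 31 1,3-bis(Alk) ester of (1S,2R,3S,4S)-4-[(3E)-4-carboxy-3-methylbut-3-en-1-yl]-2-(4-hydroxy-3-methoxyphenyl)-1-methylcyclobutane-1,3-dicarboxylic acid; 8 (4R,4aS,6S,7S,7aR)-2,4,7-trimethyloctahydro-1H-cyclopenta[c]pyridin-6-ol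
Product: 32 CNP0251577.3 (target)
Conditions: 8 (1.3 equiv), PPh3 (2.5 equiv), DIAD (2.5 equiv), THF/CH2Cl2 2:1, 0 → 25 °C
Reagents that add atoms: none
Why: Third Mitsunobu inversion: the unhindered enoic acid (pKa about 5) is engaged before the phenol, its carboxylate displaces the alkoxyphosphonium ion of 8 with inversion to the (6R) ester, and neither the olefin geometry nor any ring stereocenter is touched.

**Compound list**

1 | 3-bromo-4,5-dimethylpyridine | Cc1cncc(Br)c1C | starting material
2 | N-methoxy-N-methylpropanamide | CCC(=O)N(C)OC | starting material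
3 | 1-(3-bromo-5-methylpyridin-4-yl)butan-2-one | CCC(=O)Cc1c(C)cncc1Br | intermediate
4 | 4,7-dimethyl-5,7-dihydro-6H-cyclopenta[c]pyridin-6-one (racemic, C7 labile) | CC1C(=O)Cc2c(C)cncc21 | intermediate
5 | 2,4,7-trimethyl-6-oxo-6,7-dihydro-5H-cyclopenta[c]pyridin-2-ium iodide | CC1C(=O)Cc2c(C)c[n+](C)cc21.[I-] | intermediate
6 | (4R,4aS,7aR)-2,4,7-trimethyl-6-oxooctahydro-1H-cyclopenta[c]pyridin-2-ium iodide (both C7 epimers) | O=C1C[C@@H]2[C@@H](C[NH+](C)C[C@@H]2C)C1C.[I-] | intermediate
7 | (4R,4aS,7S,7aR)-2,4,7-trimethyloctahydro-6H-cyclopenta[c]pyridin-6-one | O=C1C[C@@H]2[C@@H](CN(C)C[C@@H]2C)[C@@H]1C | intermediate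
8 | (4R,4aS,6S,7S,7aR)-2,4,7-trimethyloctahydro-1H-cyclopenta[c]pyridin-6-ol (OH on the concave face, trans to 7-methyl) | O[C@H]1C[C@@H]2[C@@H](CN(C)C[C@@H]2C)[C@@H]1C | intermediate
9 | 4-iodo-2-methoxyphenol | COc1cc(I)ccc1O | starting material
10 | 4-iodo-2-methoxyphenyl acetate | COc1cc(I)ccc1OC(C)=O | intermediate
11 | tert-butyl acetoacetate | CC(=O)CC(=O)OC(C)(C)C | starting material
12 | tert-butyl (E)-3-{[(trifluoromethyl)sulfonyl]oxy}but-2-enoate | CC(C)(C)OC(=O)/C=C(\C)OS(=O)(=O)C(F)(F)F | intermediate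
13 | methyl coumalate (methyl 2-oxo-2H-pyran-5-carboxylate) | COC(=O)C1=COC(=O)C=C1 | starting material
14 | 8-aminoquinoline | Nc1cccc2cccnc12 | starting material
15 | methyl 3-oxo-2-oxabicyclo[2.2.0]hex-5-ene-6-carboxylate (racemic, cis-fused) | COC(=O)C1=C[C@@H]2C(=O)O[C@H]12 | intermediate
16 | cis-3-(methoxycarbonyl)cyclobutane-1-carboxylic acid | COC(=O)[C@H]1C[C@@H](C(=O)O)C1 | intermediate
17 | methyl cis-3-(quinolin-8-ylcarbamoyl)cyclobutane-1-carboxylate | COC(=O)[C@H]1C[C@@H](C(=O)Nc2cccc3cccnc23)C1 | intermediate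
18 | iodoethene | C=CI | starting material
19 | racemic methyl (1R*,2S*,3S*)-2-ethenyl-3-(quinolin-8-ylcarbamoyl)cyclobutane-1-carboxylate (all-cis; one enantiomer drawn) | C1[C@H](C(=O)Nc2cccc3cccnc23)[C@H](C=C)[C@@H]1C(=O)OC | intermediate
20 | methyl (1R,2S,3S)-2-ethenyl-3-(quinolin-8-ylcarbamoyl)cyclobutane-1-carboxylate | C1[C@H](C(=O)Nc2cccc3cccnc23)[C@H](C=C)[C@@H]1C(=O)OC | intermediate
21 | methyl (1R,2S,3R)-2-ethenyl-3-(quinolin-8-ylcarbamoyl)cyclobutane-1-carboxylate (epimer of 20 at the amide-bearing carbon: amide trans to vinyl, ester cis to vinyl) | C1[C@@H](C(=O)Nc2cccc3cccnc23)[C@H](C=C)[C@@H]1C(=O)OC | intermediate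
22 | methyl (1R,2S,3R)-2-ethenyl-1-methyl-3-(quinolin-8-ylcarbamoyl)cyclobutane-1-carboxylate (ester cis to vinyl; amide and methyl on the other face) | C1[C@@H](C(=O)Nc2cccc3cccnc23)[C@H](C=C)[C@]1(C)C(=O)OC | intermediate
23 | B-alkyl-9-borabicyclo[3.3.1]nonane from 22 (boron on the terminal carbon of the former vinyl group) | C1[C@@H](C(=O)Nc2cccc3cccnc23)[C@H](CCB2C3CCCC2CCC3)[C@]1(C)C(=O)OC | intermediate
24 | methyl (1R,2S,3R)-2-[(3E)-5-tert-butoxy-3-methyl-5-oxopent-3-en-1-yl]-1-methyl-3-(quinolin-8-ylcarbamoyl)cyclobutane-1-carboxylate (configuration as 22) | C1[C@@H](C(=O)Nc2cccc3cccnc23)[C@H](CC/C(C)=C/C(=O)OC(C)(C)C)[C@]1(C)C(=O)OC | intermediate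
25 | methyl (1S,2S,3S,4R)-4-(4-acetoxy-3-methoxyphenyl)-2-[(3E)-5-tert-butoxy-3-methyl-5-oxopent-3-en-1-yl]-1-methyl-3-(quinolin-8-ylcarbamoyl)cyclobutane-1-carboxylate (aryl, amide and methyl on one face; chain and methyl ester on the other) | CC(=O)Oc1ccc(cc1OC)[C@H]1[C@@H](C(=O)Nc2cccc3cccnc23)[C@H](CC/C(C)=C/C(=O)OC(C)(C)C)[C@]1(C)C(=O)OC | intermediate
26 | (1S,2S,3S,4R)-2-[(3E)-5-tert-butoxy-3-methyl-5-oxopent-3-en-1-yl]-4-(4-hydroxy-3-methoxyphenyl)-1-methyl-3-(quinolin-8-ylcarbamoyl)cyclobutane-1-carboxylic acid | COc1cc(ccc1O)[C@H]1[C@@H](C(=O)Nc2cccc3cccnc23)[C@H](CC/C(C)=C/C(=O)OC(C)(C)C)[C@]1(C)C(=O)O | intermediate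
27 | (4R,4aS,6R,7S,7aR)-2,4,7-trimethyloctahydro-1H-cyclopenta[c]pyridin-6-yl (1S,2S,3S,4R)-2-[(3E)-5-tert-butoxy-3-methyl-5-oxopent-3-en-1-yl]-4-(4-hydroxy-3-methoxyphenyl)-1-methyl-3-(quinolin-8-ylcarbamoyl)cyclobutane-1-carboxylate | COc1cc(ccc1O)[C@H]1[C@@H](C(=O)Nc2cccc3cccnc23)[C@H](CC/C(C)=C/C(=O)OC(C)(C)C)[C@]1(C)C(=O)O[C@@H]5C[C@@H]6[C@@H](CN(C)C[C@@H]6C)[C@@H]5C | intermediate
28 | N-Boc, O-Boc derivative of 27 (tert-butoxycarbonyl on the amide nitrogen and on the phenol oxygen) | CC(C)(C)OC(=O)Oc1ccc(cc1OC)[C@H]1[C@@H](C(=O)N(C(=O)OC(C)(C)C)c2cccc3cccnc23)[C@H](CC/C(C)=C/C(=O)OC(C)(C)C)[C@]1(C)C(=O)O[C@@H]5C[C@@H]6[C@@H](CN(C)C[C@@H]6C)[C@@H]5C | intermediate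
29 | (1S,2R,3S,4S)-4-[(3E)-5-tert-butoxy-3-methyl-5-oxopent-3-en-1-yl]-2-(4-hydroxy-3-methoxyphenyl)-3-methyl-3-({[(4R,4aS,6R,7S,7aR)-2,4,7-trimethyloctahydro-1H-cyclopenta[c]pyridin-6-yl]oxy}carbonyl)cyclobutane-1-carboxylic acid | COc1cc(ccc1O)[C@H]1[C@@H](C(=O)O)[C@H](CC/C(C)=C/C(=O)OC(C)(C)C)[C@]1(C)C(=O)O[C@@H]5C[C@@H]6[C@@H](CN(C)C[C@@H]6C)[C@@H]5C | intermediate
30 | bis[(4R,4aS,6R,7S,7aR)-2,4,7-trimethyloctahydro-1H-cyclopenta[c]pyridin-6-yl] (1S,2R,3S,4S)-4-[(3E)-5-tert-butoxy-3-methyl-5-oxopent-3-en-1-yl]-2-(4-hydroxy-3-methoxyphenyl)-1-methylcyclobutane-1,3-dicarboxylate | COc1cc(ccc1O)[C@H]1[C@@H](C(=O)O[C@@H]3C[C@@H]4[C@@H](CN(C)C[C@@H]4C)[C@@H]3C)[C@H](CC/C(C)=C/C(=O)OC(C)(C)C)[C@]1(C)C(=O)O[C@@H]5C[C@@H]6[C@@H](CN(C)C[C@@H]6C)[C@@H]5C | intermediate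
31 | 1,3-bis[(4R,4aS,6R,7S,7aR)-2,4,7-trimethyloctahydro-1H-cyclopenta[c]pyridin-6-yl] ester of (1S,2R,3S,4S)-4-[(3E)-4-carboxy-3-methylbut-3-en-1-yl]-2-(4-hydroxy-3-methoxyphenyl)-1-methylcyclobutane-1,3-dicarboxylic acid (side-chain acid free) | COc1cc(ccc1O)[C@H]1[C@@H](C(=O)O[C@@H]3C[C@@H]4[C@@H](CN(C)C[C@@H]4C)[C@@H]3C)[C@H](CC/C(C)=C/C(=O)O)[C@]1(C)C(=O)O[C@@H]5C[C@@H]6[C@@H](CN(C)C[C@@H]6C)[C@@H]5C | intermediate
32 | CNP0251577.3 | COc1cc([C@H]2[C@@H](C(=O)O[C@@H]3C[C@@H]4[C@@H](CN(C)C[C@@H]4C)[C@@H]3C)[C@H](CC/C(C)=C/C(=O)O[C@@H]3C[C@@H]4[C@@H](CN(C)C[C@@H]4C)[C@@H]3C)[C@]2(C)C(=O)O[C@@H]2C[C@@H]3[C@@H](CN(C)C[C@@H]3C)[C@@H]2C)ccc1O | target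

**Totals and risks**

Total step count: 18. Longest linear sequence: 11 steps (13 to 32, steps 8 to 18); the alkaloid branch is 5 steps (steps 1 to 5) and enters at steps 15, 17 and 18.

The three steps most likely to fail:

Step 4 is the least secure: no pyridinium salt substituted at both β carbons and the γ carbon has been hydrogenated enantioselectively, and either the enantioselectivity or the all-cis selectivity may be low. The fallback sets out from 5. Hydrogenation over Rh/Al2O3 (5% Rh) in MeOH (H2, 5 bar, 25 °C), which reduces the pyridinium ring much faster than the ketone, delivers all ring hydrogens from one face and gives the racemic ammonium iodide F1. K2CO3 in MeOH turns it into the racemic cis-fused amino ketone F2. F2 is resolved by fractional crystallisation from EtOH with enantiopure O,O′-di-p-toluoyltartaric acid, from which the wanted enantiomer separates as the less soluble 1:1 di-p-toluoyltartrate salt F3 (the acid is taken from whichever series makes the salt of 7 the less soluble one). 1 M NaOH/CH2Cl2 then liberates 7, where the route is rejoined.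

Step 13 must functionalise a C–H bond next to the quaternary carbon and cis to its methyl group, which may be too hindered for the bulky bidentate palladacycle. The fallback sets out from 24.
- The auxiliary is removed first: Boc2O/DMAP in MeCN gives the N-Boc amide F4.
- LiOH/H2O2 (THF/H2O, 0 °C; Na2SO3; 1 M HCl to pH 3), under which the hindered methyl ester and the tert-butyl ester survive, gives the C3 monoacid F5.
- The free ring carboxylate then directs the arylation itself through a smaller palladacycle, again cis to the carboxyl group (Pd(OAc)2, N-acetylglycine, 10, Ag2CO3, HFIP, 80 °C), giving the arylated acid F6.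
- Amidation with 14 (EDC·HCl, DMAP, CH2Cl2, 40 °C) then gives 25, where the route is rejoined.

Step 15 asks a carboxylate on a quaternary carbon to displace the activated, flanked secondary alcohol; elimination of 8 or acyl transfer with retention may win under Mitsunobu conditions. The fallback sets out from 8. Methanesulfonyl chloride and Et3N (CH2Cl2, 0 °C) give the concave-face mesylate F7, in which the ring nitrogen cannot reach the backside of C6. Acid 26 is converted into its caesium carboxylate with CsHCO3 (1.05 equiv, DMF, 25 °C), which leaves the phenol protonated. The carboxylate is then alkylated by the preformed mesylate at 50 °C with inversion, which gives 27, where the route is rejoined.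

Further compounds

F1 | step 4 | racemic all-cis 2,4,7-trimethyl-6-oxooctahydro-1H-cyclopenta[c]pyridin-2-ium iodide (both C7 epimers; one enantiomer drawn) | O=C1C[C@@H]2[C@@H](C[NH+](C)C[C@@H]2C)C1C.[I-]
F2 | step 4 | racemic (4R*,4aS*,7S*,7aR*)-2,4,7-trimethyloctahydro-6H-cyclopenta[c]pyridin-6-one (one enantiomer drawn) | O=C1C[C@@H]2[C@@H](CN(C)C[C@@H]2C)[C@@H]1C
F3 | step 4 | 1:1 salt of 7 with O,O′-di-p-toluoyltartaric acid (the structure does not show the hand of the acid) | O=C1C[C@@H]2[C@@H](C[NH+](C)C[C@@H]2C)[C@@H]1C.OC(=O)C(OC(=O)c1ccc(C)cc1)C(OC(=O)c1ccc(C)cc1)C([O-])=O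
F4 | step 13 | N-Boc derivative of 24 (tert-butoxycarbonyl on the amide nitrogen) | C1[C@@H](C(=O)N(C(=O)OC(C)(C)C)c2cccc3cccnc23)[C@H](CC/C(C)=C/C(=O)OC(C)(C)C)[C@]1(C)C(=O)OC
F5 | step 13 | 2-[(3E)-5-tert-butoxy-3-methyl-5-oxopent-3-en-1-yl]-3-(methoxycarbonyl)-3-methylcyclobutane-1-carboxylic acid (configuration as 24: carboxyl trans to the chain; methyl ester cis to the chain) | C1[C@@H](C(=O)O)[C@H](CC/C(C)=C/C(=O)OC(C)(C)C)[C@]1(C)C(=O)OC
F6 | step 13 | 2-(4-acetoxy-3-methoxyphenyl)-4-[(3E)-5-tert-butoxy-3-methyl-5-oxopent-3-en-1-yl]-3-(methoxycarbonyl)-3-methylcyclobutane-1-carboxylic acid (configuration as 25) | CC(=O)Oc1ccc(cc1OC)[C@H]1[C@@H](C(=O)O)[C@H](CC/C(C)=C/C(=O)OC(C)(C)C)[C@]1(C)C(=O)OC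
F7 | step 15 | (4R,4aS,6S,7S,7aR)-2,4,7-trimethyloctahydro-1H-cyclopenta[c]pyridin-6-yl methanesulfonate | CS(=O)(=O)O[C@H]1C[C@@H]2[C@@H](CN(C)C[C@@H]2C)[C@@H]1C
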